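**Strategy.** Numbering: ten-membered ring C1 (fusion CH)–C2–C3–C4(=CH2)–C5(prenyl)–C6–C7(acrylate)–C8–C9–C10 (fusion C–Me); cyclobutane C1, C10, C11 (isopropenyl), C12. The route rests on cutting C2–C3. C4 with its exocyclic methylene and the ring CH2 C3 form a 2-substituted allyl unit whose two termini are interchangeable; tied as its allylic ester to a C2 acetic acid arm, it gives a 12-membered lactone. An Ireland–Claisen rearrangement of this lactone forms C2–C3, expels the C(=O)–O link from the ring (12 → 10) and regenerates the C4 methylidene; the carboxyl left on C2 is then removed. All five stereocentres are set beforehand.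

Key step: step 21

Assumption: the sense of induction of CuI/(R)-Tol-BINAP in step 18 is assigned by analogy; if it proves opposite, (S)-Tol-BINAP is used.

**Cyclobutane fragment (steps 1–11)**

Step 1
Reactants: 1 3-bromofuran; 2 (3-bromopropoxy)(tert-butyl)dimethylsilane
Product: 4 tert-butyl[3-(furan-3-yl)propoxy]dimethylsilane, via Grignard reagent 3 (not isolated)
Conditions: 2, Mg, THF, rt; then 1, NiCl2(dppp) (2 mol%), THF, 0 °C → reflux
Reagents that add atoms: none
Why: Kumada–Corriu coupling joins the alkyl Grignard reagent to C3 of the furan, the position of the bromide fixing the regiochemistry; no stereocentre is formed.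

Step 2
Reactants: 4 tert-butyl[3-(furan-3-yl)propoxy]dimethylsilane
Product: 5 4-[3-(tert-butyldimethylsilyloxy)propyl]-5-hydroxyfuran-2(5H)-one (racemic hemiacetal)
Conditions: O2, hv (visible), rose bengal (cat.), i-Pr2NEt, CH2Cl2, −78 °C → rt
Reagents that add atoms: oxygen (O=O)
Why: [4+2] addition of singlet oxygen gives the furan endoperoxide, and the hindered base removes the less shielded C5–H (Kernan–Faulkner photooxygenation), so the carbonyl forms remote from the side chain and the 4-alkyl-5-hydroxybutenolide should result.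

Step 3
Reactants: 5 4-[3-(tert-butyldimethylsilyloxy)propyl]-5-hydroxyfuran-2(5H)-one; 6 (1R,2S,5R)-menthol
Product: 7 (5R)-4-[3-(tert-butyldimethylsilyloxy)propyl]-5-[(1R,2S,5R)-menthyloxy]furan-2(5H)-one
Conditions: PPTS (cat.), benzene, reflux (Dean–Stark); chromatography; the 5S epimer is re-equilibrated under the same conditions
Reagents that add atoms: none
Why: Acid-catalysed acetalisation of the pseudo-acid (Feringa-type menthyloxybutenolide); the C5 epimers are diastereomers that interconvert through the oxocarbenium ion, so the 5R isomer is collected and the 5S isomer recycled.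

Step 4
Reactants: 7 (5R)-menthyloxybutenolide; 8 1,1-diethoxyethene
Product: 9 (1S,4R,5R)-5-[3-(tert-butyldimethylsilyloxy)propyl]-6,6-diethoxy-4-[(1R,2S,5R)-menthyloxy]-3-oxabicyclo[3.2.0]heptan-2-one (cis-fused; cyclobutane anti to the menthyloxy group)
Conditions: hv (medium-pressure Hg lamp, Pyrex), acetone, −20 °C, 8 (10 equiv)
Reagents that add atoms: none
Why: Sensitised enone–alkene [2+2] photocycloaddition: the electron-rich ketene acetal should add head-to-tail (acetal carbon to the β-carbon), the lactone enforces the cis fusion that puts the future C10 methyl carbon and the C11 carbonyl on one face, and attack anti to the menthyloxy group sets the absolute configuration of C10 and C11 (the syn adduct is a separable diastereomer).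

Step 5
Reactants: 9 photoadduct
Product: 10 (1R,2S)-2-acetyl-1-[3-(tert-butyldimethylsilyloxy)propyl]-4,4-diethoxycyclobutane-1-carbaldehyde (acetyl cis to formyl)
Conditions: MeLi (1.05 equiv), THF, −78 °C; AcOH at −78 °C, then H2O, rt
Reagents that add atoms: methyllithium ([Li]C)
Why: Single addition of MeLi to the lactone carbonyl gives a lithium hemiketal that should persist at low temperature; on protonation it opens to the methyl ketone and the freed hemiacetal loses menthol to give the aldehyde, with the C11 acetyl and the formyl on C10 kept cis.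

Step 6
Reactants: 10 keto aldehyde
Product: 12 1-[(1S,2R)-2-[3-(tert-butyldimethylsilyloxy)propyl]-3,3-diethoxy-2-methylcyclobutyl]ethan-1-one (acetyl cis to methyl), via tosylhydrazone 11 (not isolated)
Conditions: TsNHNH2 (1.0 equiv), EtOH, rt; then catecholborane, CHCl3, 0 °C; NaOAc·3H2O, reflux
Reagents that add atoms: none
Why: The aldehyde condenses with the hydrazide much faster than the hindered ketone, and Kabalka reduction of the tosylhydrazone (hydride transfer, loss of sulfinate and N2) turns CHO into the C10 methyl group without base, so the ketone α-carbon C11 is not epimerised.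

Step 7
Reactants: 12 methyl ketone
Product: 13 tert-butyl{3-[(1R,4R)-2,2-diethoxy-1-methyl-4-(prop-1-en-2-yl)cyclobutyl]propoxy}dimethylsilane (isopropenyl cis to methyl)
Conditions: Zn, CH2Br2, TiCl4, THF–CH2Cl2, 0 °C → rt (Lombardo reagent)
Reagents that add atoms: dibromomethane (BrCBr)
Why: Lombardo–Takai methylenation converts the methyl ketone into the isopropenyl group without base, so C11 keeps its configuration and the ketal and silyl ether survive.

Step 8
Reactants: 13 ketal silyl ether
Product: 14 (2R,3R)-2-(3-hydroxypropyl)-2-methyl-3-(prop-1-en-2-yl)cyclobutan-1-one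
Conditions: 1 M HCl, THF, rt
Reagents that add atoms: water (O)
Why: Acid hydrolysis unmasks the cyclobutanone and cleaves the primary silyl ether in one operation; the 1,1-disubstituted alkene should be inert to dilute acid at room temperature.

Step 9
Reactants: 14 cyclobutanone
Product: 15 tert-butyl 2-[(2R,3R)-2-(3-hydroxypropyl)-2-methyl-3-(prop-1-en-2-yl)cyclobutylidene]acetate (E/Z mixture)
Conditions: tert-butyl diethylphosphonoacetate, NaH (2.2 equiv), THF, 0 °C → rt
Reagents that add atoms: tert-butyl diethylphosphonoacetate (CCOP(=O)(OCC)CC(=O)OC(C)(C)C)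
Why: Horner–Wadsworth–Emmons olefination of the strained cyclobutanone installs C2 and its carboxyl carbon; the alkene geometry is irrelevant because it is reduced next.

Step 10
Reactants: 15 alkylidene ester
Product: 16 tert-butyl 2-[(1S,2S,3R)-2-(3-hydroxypropyl)-2-methyl-3-(prop-1-en-2-yl)cyclobutyl]acetate (acetate arm, methyl and isopropenyl all cis)
Conditions: [(Ph3P)CuH]6 (Stryker's reagent), benzene–H2O, rt
Reagents that add atoms: none
Why: Copper hydride conjugate reduction: the bulky hydride should reach C1 from the ring face opposite the vicinal C10 methyl and the cis-1,3 isopropenyl group, so the acetate arm ends up cis to both (sets C1), while the isolated alkene and the alcohol are untouched.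

Step 11
Reactants: 16 hydroxy ester
Product: 18 methyl (2E)-5-[(1S,2S,4R)-2-(2-tert-butoxy-2-oxoethyl)-1-methyl-4-(prop-1-en-2-yl)cyclobutyl]pent-2-enoate, via aldehyde 17 (not isolated)
Conditions: Dess–Martin periodinane, NaHCO3, CH2Cl2, rt; then Ph3P=CHCO2Me, rt
Reagents that add atoms: methyl (triphenylphosphoranylidene)acetate (COC(=O)C=P(c1ccccc1)(c1ccccc1)c1ccccc1)
Why: Dess–Martin oxidation followed in the same flask by Wittig olefination with a stabilised ylide gives the (E)-enoate, the acceptor for the conjugate addition that creates C7.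

**C4–C6 fragment with the prenyl group (steps 12–17)**

Step 12
Reactants: 19 1-(tert-butyldimethylsilyloxy)propan-2-one
Product: 20 ethyl (2E)-4-(tert-butyldimethylsilyloxy)-3-methylbut-2-enoate
Conditions: triethyl phosphonoacetate, NaH, THF, 0 °C → rt; E isomer separated
Reagents that add atoms: triethyl phosphonoacetate (CCOC(=O)CP(=O)(OCC)OCC)
Why: Horner–Wadsworth–Emmons olefination of the ketone places the larger silyloxymethyl group trans to the ester, leaving the methyl group cis to the carbonyl as step 15 requires.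

Step 13
Reactants: 20 ethyl ester
Product: 21 (2E)-4-(tert-butyldimethylsilyloxy)-3-methylbut-2-enoic acid
Conditions: LiOH, THF–H2O, rt; then 1 M HCl to pH 4, 0 °C
Reagents that add atoms: lithium hydroxide ([Li+].[OH-])
Why: Saponification of the ethyl ester; the silyl ether and the alkene geometry are stable to aqueous hydroxide.

Step 14
Reactants: 21 acid; 22 (S)-4-benzyloxazolidin-2-one
Product: 24 (4S)-4-benzyl-3-[(2E)-4-(tert-butyldimethylsilyloxy)-3-methylbut-2-enoyl]oxazolidin-2-one, via mixed anhydride 23 (not isolated)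
Conditions: PivCl, Et3N, THF, −20 °C; then 22, LiCl, rt
Reagents that add atoms: none
Why: N-Acylation of the oxazolidinone through the pivalic mixed anhydride (LiCl-assisted), the hindered pivaloyl carbonyl directing attack to the enoyl carbonyl.

Step 15
Reactants: 24 enoyl imide
Product: 25 (4S)-4-benzyl-3-{(2S)-2-[3-(tert-butyldimethylsilyloxy)prop-1-en-2-yl]-5-methylhex-4-enoyl}oxazolidin-2-one
Conditions: NaHMDS, THF, −78 °C; 1-bromo-3-methylbut-2-ene, −78 → −40 °C
Reagents that add atoms: 1-bromo-3-methylbut-2-ene (CC(C)=CCBr)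
Why: Evans-type deconjugative alkylation: the base removes a γ-hydrogen of the methyl group cis to the carbonyl to give the chelated (Z)-dienolate, which is alkylated at the α-carbon from the face opposite the benzyl group; this sets C5 and turns the former methyl into the terminal methylene.

Step 16
Reactants: 25 alkylated imide
Product: 26 (2S)-2-[3-(tert-butyldimethylsilyloxy)prop-1-en-2-yl]-5-methylhex-4-en-1-ol
Conditions: LiBH4, MeOH (1 equiv), Et2O, 0 °C
Reagents that add atoms: none
Why: Reductive cleavage of the imide gives the primary alcohol and returns the auxiliary; fast hydride reduction at 0 °C should avoid epimerisation of the allylic α-stereocentre.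

Step 17
Reactants: 26 alcohol
Product: 27 tert-butyl{[(3S)-3-(bromomethyl)-6-methyl-2-methylidenehept-5-en-1-yl]oxy}dimethylsilane
Conditions: CBr4, PPh3, CH2Cl2, 0 °C
Reagents that add atoms: carbon tetrabromide (BrC(Br)(Br)Br)
Why: Appel bromination of the primary alcohol under neutral conditions; the stereocentre is not involved.

**Fragment union and endgame (steps 18–24)**

Step 18
Reactants: 18 (E)-enoate; 27 bromide
Product: 29 methyl 3-{2-[(1S,2S,4R)-2-(2-tert-butoxy-2-oxoethyl)-1-methyl-4-(prop-1-en-2-yl)cyclobutyl]ethyl}-5-[3-(tert-butyldimethylsilyloxy)prop-1-en-2-yl]-8-methylnon-7-enoate (C5 and C7 of the target numbering as in the target), via Grignard reagent 28 (not isolated)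
Conditions: 27, Mg, Et2O, rt; then CuI (5 mol%), (R)-Tol-BINAP (6 mol%), 18, t-BuOMe, −40 °C
Reagents that add atoms: none
Why: Copper-catalysed asymmetric conjugate addition of a Grignard reagent to an (E)-enoate (Feringa conditions): the chiral copper complex selects the enoate face and so sets C7, the hindered tert-butyl ester is not attacked at −40 °C, and the product carries the acetate arm needed for the acrylate.

Step 19
Reactants: 29 diester
Product: 31 2-[(1S,2S,3R)-2-{5-(3-hydroxyprop-1-en-2-yl)-3-(2-methoxy-2-oxoethyl)-8-methylnon-7-en-1-yl}-2-methyl-3-(prop-1-en-2-yl)cyclobutyl]acetic acid (seco acid), via trimethylsilyl ester 30 (not isolated)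
Conditions: TMSOTf, 2,6-lutidine, CH2Cl2, 0 °C; then TBAF, THF, rt; pH 4 work-up
Reagents that add atoms: none
Why: Silyl triflate with a hindered base converts the tert-butyl ester into a silyl ester by loss of isobutene and leaves the methyl ester intact; fluoride then removes both silyl groups to free the acid and the allylic alcohol.

Step 20
Reactants: 31 seco acid
Product: 33 methyl 2-[12-methyl-6-methylidene-7-(3-methylbut-2-en-1-yl)-3-oxo-13-(prop-1-en-2-yl)-4-oxabicyclo[10.2.0]tetradecan-9-yl]acetate (12-membered lactone; stereocentres unchanged), via mixed anhydride 32 (not isolated)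
Conditions: 2,4,6-trichlorobenzoyl chloride, Et3N, THF, rt; then DMAP, toluene (2 mM), 80 °C, slow addition
Reagents that add atoms: none
Why: Yamaguchi macrolactonisation under high dilution closes the 12-membered ring by acylation of the unhindered primary allylic alcohol; no stereocentre is affected.

Step 21
Reactants: 33 12-membered lactone
Product: 35 7-(2-methoxy-2-oxoethyl)-10-methyl-4-methylidene-5-(3-methylbut-2-en-1-yl)-11-(prop-1-en-2-yl)bicyclo[8.2.0]dodecane-2-carboxylic acid (C2 epimers), via bis(silyl ketene acetal) 34 (not isolated)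
Conditions: LDA (2.5 equiv), TMSCl–Et3N, THF, −78 °C (internal quench); then toluene, 80 °C; 1 M HCl work-up
Reagents that add atoms: none
Why: Both esters are converted into silyl ketene acetals, but only the lactone-derived one is an allyl vinyl ether, so it alone undergoes the [3,3]-sigmatropic (Ireland–Claisen) shift: C2 bonds to the exocyclic methylene carbon, which becomes ring atom C3, the O–CH2 bond breaks and that CH2 becomes the C4 methylidene. The closest known reaction type is the Ireland–Claisen ring contraction of macrocyclic allylic lactones (alicyclic Claisen rearrangement), run here on a lactone whose alkene is exocyclic, so that only the carbonyl carbon and the ring oxygen leave the ring (12 → 10). The ten-membered ring closes in a concerted suprafacial mode through a six-membered chair- or boat-like array bridged by the seven-atom chain C5–C10/C1; no open-chain intermediate is formed, so oligomerisation cannot compete. The only new stereocentre, C2, is uncontrolled and need not be controlled, because its carboxyl group is removed in step 22. The step needs chemoselectivity between the two ketene acetals and regioselectivity for the methylene terminus; the substrate secures both, since the methyl ester ketene acetal has no allyl partner and reverts to the ester on work-up, and the [3,3] topology allows bonding only at the alkene terminus. The gain of a carboxyl C=O should pay for the transannular strain of the trans-fused bicyclo[8.2.0]dodecane.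

Step 22
Reactants: 35 ring-contracted acid
Product: 37 methyl 2-[10-methyl-4-methylidene-5-(3-methylbut-2-en-1-yl)-11-(prop-1-en-2-yl)bicyclo[8.2.0]dodecan-7-yl]acetate (ring stereocentres as in the target), via Barton ester 36 (not isolated)
Conditions: N-hydroxypyridine-2-thione, DCC, DMAP (cat.), CH2Cl2, dark, rt; then t-BuSH (excess), hv (tungsten lamp), benzene, rt
Reagents that add atoms: none
Why: Barton reductive decarboxylation: photolysis of the thiohydroxamate ester gives the acyloxy radical, which loses CO2, and the C2 radical takes hydrogen from the thiol, used in excess to outrun cyclisation onto nearby alkenes; this erases the C2 stereocentre.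

Step 23
Reactants: 37 methyl ester
Product: 38 methyl 3-(dimethylamino)-2-[10-methyl-4-methylidene-5-(3-methylbut-2-en-1-yl)-11-(prop-1-en-2-yl)bicyclo[8.2.0]dodecan-7-yl]propanoate (α-epimers)
Conditions: LDA, THF, −78 °C; CH2=NMe2+ I− (Eschenmoser's salt), −78 °C → rt
Reagents that add atoms: Eschenmoser's salt (C=[N+](C)C.[I-])
Why: Mannich reaction of the ester enolate, the only enolisable position, with the iminium salt installs the future methylene carbon; the new α-stereocentre is destroyed in step 24.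

Step 24
Reactants: 38 Mannich base
Product: 40 methyl 2-[(1R,5R,7S,10S,11R)-10-methyl-4-methylidene-5-(3-methylbut-2-en-1-yl)-11-(prop-1-en-2-yl)bicyclo[8.2.0]dodecan-7-yl]prop-2-enoate (target), via ammonium iodide 39 (not isolated)
Conditions: MeI, MeOH, rt; then DBU, CH2Cl2, rt
Reagents that add atoms: none
Why: N-Methylation followed by base-induced β-elimination of trimethylamine (E1cB, Hofmann-type) gives the α-methylene ester, which completes the target without touching any stereocentre.

**Compound list**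

1 | 3-bromofuran | Brc1ccoc1 | starting material
2 | (3-bromopropoxy)(tert-butyl)dimethylsilane | BrCCCO[Si](C)(C)C(C)(C)C | starting material
3 | [3-(tert-butyldimethylsilyloxy)propyl]magnesium bromide | Br[Mg]CCCO[Si](C)(C)C(C)(C)C | intermediate
4 | tert-butyl[3-(furan-3-yl)propoxy]dimethylsilane | CC(C)(C)[Si](C)(C)OCCCc1ccoc1 | intermediate
5 | 4-[3-(tert-butyldimethylsilyloxy)propyl]-5-hydroxyfuran-2(5H)-one (racemic) | O=C1C=C(CCCO[Si](C)(C)C(C)(C)C)C(O)O1 | intermediate
6 | (1R,2S,5R)-menthol | CC(C)[C@@H]1CC[C@@H](C)C[C@H]1O | starting material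
7 | (5R)-4-[3-(tert-butyldimethylsilyloxy)propyl]-5-[(1R,2S,5R)-menthyloxy]furan-2(5H)-one | O=C1C=C(CCCO[Si](C)(C)C(C)(C)C)[C@H](O[C@@H]2C[C@H](C)CC[C@H]2C(C)C)O1 | intermediate
8 | 1,1-diethoxyethene | C=C(OCC)OCC | starting material
9 | (1S,4R,5R)-5-[3-(tert-butyldimethylsilyloxy)propyl]-6,6-diethoxy-4-[(1R,2S,5R)-menthyloxy]-3-oxabicyclo[3.2.0]heptan-2-one | CCOC2(OCC)C[C@@H]3C(=O)O[C@@H](O[C@@H]4C[C@H](C)CC[C@H]4C(C)C)[C@]23CCCO[Si](C)(C)C(C)(C)C | intermediate
10 | (1R,2S)-2-acetyl-1-[3-(tert-butyldimethylsilyloxy)propyl]-4,4-diethoxycyclobutane-1-carbaldehyde | CCOC2(OCC)C[C@H](C(C)=O)[C@@]2(C=O)CCCO[Si](C)(C)C(C)(C)C | intermediate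
11 | N'-tosylhydrazone of aldehyde 10 | CCOC2(OCC)C[C@H](C(C)=O)[C@@]2(C=NNS(=O)(=O)c1ccc(C)cc1)CCCO[Si](C)(C)C(C)(C)C | intermediate
12 | 1-[(1S,2R)-2-[3-(tert-butyldimethylsilyloxy)propyl]-3,3-diethoxy-2-methylcyclobutyl]ethan-1-one | CCOC2(OCC)C[C@H](C(C)=O)[C@@]2(C)CCCO[Si](C)(C)C(C)(C)C | intermediate
13 | tert-butyl{3-[(1R,4R)-2,2-diethoxy-1-methyl-4-(prop-1-en-2-yl)cyclobutyl]propoxy}dimethylsilane | CCOC2(OCC)C[C@H](C(C)=C)[C@@]2(C)CCCO[Si](C)(C)C(C)(C)C | intermediate
14 | (2R,3R)-2-(3-hydroxypropyl)-2-methyl-3-(prop-1-en-2-yl)cyclobutan-1-one | O=C2C[C@H](C(C)=C)[C@@]2(C)CCCO | intermediate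
15 | tert-butyl 2-[(2R,3R)-2-(3-hydroxypropyl)-2-methyl-3-(prop-1-en-2-yl)cyclobutylidene]acetate (E/Z mixture) | CC(C)(C)OC(=O)C=C2C[C@H](C(C)=C)[C@@]2(C)CCCO | intermediate
16 | tert-butyl 2-[(1S,2S,3R)-2-(3-hydroxypropyl)-2-methyl-3-(prop-1-en-2-yl)cyclobutyl]acetate | CC(C)(C)OC(=O)C[C@@H]2C[C@H](C(C)=C)[C@@]2(C)CCCO | intermediate
17 | tert-butyl 2-[(1S,2S,3R)-2-methyl-2-(3-oxopropyl)-3-(prop-1-en-2-yl)cyclobutyl]acetate | CC(C)(C)OC(=O)C[C@@H]2C[C@H](C(C)=C)[C@@]2(C)CCC=O | intermediate
18 | methyl (2E)-5-[(1S,2S,4R)-2-(2-tert-butoxy-2-oxoethyl)-1-methyl-4-(prop-1-en-2-yl)cyclobutyl]pent-2-enoate | CC(C)(C)OC(=O)C[C@@H]2C[C@H](C(C)=C)[C@@]2(C)CC/C=C/C(=O)OC | intermediate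
19 | 1-(tert-butyldimethylsilyloxy)propan-2-one | CC(=O)CO[Si](C)(C)C(C)(C)C | starting material
20 | ethyl (2E)-4-(tert-butyldimethylsilyloxy)-3-methylbut-2-enoate | CCOC(=O)/C=C(\C)CO[Si](C)(C)C(C)(C)C | intermediate
21 | (2E)-4-(tert-butyldimethylsilyloxy)-3-methylbut-2-enoic acid | OC(=O)/C=C(\C)CO[Si](C)(C)C(C)(C)C | intermediate
22 | (S)-4-benzyloxazolidin-2-one | O=C1N[C@@H](Cc2ccccc2)CO1 | starting material
23 | mixed pivalic anhydride of acid 21 | CC(C)(C)C(=O)OC(=O)/C=C(\C)CO[Si](C)(C)C(C)(C)C | intermediate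
24 | (4S)-4-benzyl-3-[(2E)-4-(tert-butyldimethylsilyloxy)-3-methylbut-2-enoyl]oxazolidin-2-one | O=C1OC[C@H](Cc2ccccc2)N1C(=O)/C=C(\C)CO[Si](C)(C)C(C)(C)C | intermediate
25 | (4S)-4-benzyl-3-{(2S)-2-[3-(tert-butyldimethylsilyloxy)prop-1-en-2-yl]-5-methylhex-4-enoyl}oxazolidin-2-one | O=C1OC[C@H](Cc2ccccc2)N1C(=O)[C@H](C(=C)CO[Si](C)(C)C(C)(C)C)CC=C(C)C | intermediate
26 | (2S)-2-[3-(tert-butyldimethylsilyloxy)prop-1-en-2-yl]-5-methylhex-4-en-1-ol | OC[C@H](C(=C)CO[Si](C)(C)C(C)(C)C)CC=C(C)C | intermediate
27 | tert-butyl{[(3S)-3-(bromomethyl)-6-methyl-2-methylidenehept-5-en-1-yl]oxy}dimethylsilane | BrC[C@H](C(=C)CO[Si](C)(C)C(C)(C)C)CC=C(C)C | intermediate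
28 | Grignard reagent of bromide 27 | Br[Mg]C[C@H](C(=C)CO[Si](C)(C)C(C)(C)C)CC=C(C)C | intermediate
29 | methyl 3-{2-[(1S,2S,4R)-2-(2-tert-butoxy-2-oxoethyl)-1-methyl-4-(prop-1-en-2-yl)cyclobutyl]ethyl}-5-[3-(tert-butyldimethylsilyloxy)prop-1-en-2-yl]-8-methylnon-7-enoate (C5, C7 as in the target) | CC(C)(C)OC(=O)C[C@@H]2C[C@H](C(C)=C)[C@@]2(C)CC[C@H](CC(=O)OC)C[C@H](C(=C)CO[Si](C)(C)C(C)(C)C)CC=C(C)C | intermediate
30 | trimethylsilyl ester of the C2 acid (tert-butyldimethylsilyl ether retained) | C[Si](C)(C)OC(=O)C[C@@H]2C[C@H](C(C)=C)[C@@]2(C)CC[C@H](CC(=O)OC)C[C@H](C(=C)CO[Si](C)(C)C(C)(C)C)CC=C(C)C | intermediate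
31 | 2-[(1S,2S,3R)-2-{5-(3-hydroxyprop-1-en-2-yl)-3-(2-methoxy-2-oxoethyl)-8-methylnon-7-en-1-yl}-2-methyl-3-(prop-1-en-2-yl)cyclobutyl]acetic acid (seco acid) | OC(=O)C[C@@H]2C[C@H](C(C)=C)[C@@]2(C)CC[C@H](CC(=O)OC)C[C@H](C(=C)CO)CC=C(C)C | intermediate
32 | 2,4,6-trichlorobenzoic mixed anhydride of seco acid 31 | Clc1cc(Cl)c(C(=O)OC(=O)C[C@@H]2C[C@H](C(C)=C)[C@@]2(C)CC[C@H](CC(=O)OC)C[C@H](C(=C)CO)CC=C(C)C)c(Cl)c1 | intermediate
33 | methyl 2-[12-methyl-6-methylidene-7-(3-methylbut-2-en-1-yl)-3-oxo-13-(prop-1-en-2-yl)-4-oxabicyclo[10.2.0]tetradecan-9-yl]acetate (12-membered lactone) | O=C1C[C@@H]2C[C@H](C(C)=C)[C@@]2(C)CC[C@H](CC(=O)OC)C[C@@H](CC=C(C)C)C(=C)CO1 | intermediate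
34 | bis(trimethylsilyl ketene acetal) of lactone 33 | C[Si](C)(C)OC1=C[C@@H]2C[C@H](C(C)=C)[C@@]2(C)CC[C@H](C=C(OC)O[Si](C)(C)C)C[C@@H](CC=C(C)C)C(=C)CO1 | intermediate
35 | 7-(2-methoxy-2-oxoethyl)-10-methyl-4-methylidene-5-(3-methylbut-2-en-1-yl)-11-(prop-1-en-2-yl)bicyclo[8.2.0]dodecane-2-carboxylic acid (C2 epimers) | C=C1CC(C(=O)O)[C@@H]2C[C@H](C(=C)C)[C@@]2(C)CC[C@H](CC(=O)OC)C[C@H]1CC=C(C)C | intermediate
36 | 2-thioxopyridin-1(2H)-yl ester (Barton ester) of acid 35 | C=C1CC(C(=O)ON2C=CC=CC2=S)[C@@H]3C[C@H](C(=C)C)[C@@]3(C)CC[C@H](CC(=O)OC)C[C@H]1CC=C(C)C | intermediate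
37 | methyl 2-[10-methyl-4-methylidene-5-(3-methylbut-2-en-1-yl)-11-(prop-1-en-2-yl)bicyclo[8.2.0]dodecan-7-yl]acetate (ring stereocentres as in the target) | C=C1CC[C@@H]2C[C@H](C(=C)C)[C@@]2(C)CC[C@H](CC(=O)OC)C[C@H]1CC=C(C)C | intermediate
38 | methyl 3-(dimethylamino)-2-[10-methyl-4-methylidene-5-(3-methylbut-2-en-1-yl)-11-(prop-1-en-2-yl)bicyclo[8.2.0]dodecan-7-yl]propanoate (α-epimers) | C=C1CC[C@@H]2C[C@H](C(=C)C)[C@@]2(C)CC[C@H](C(CN(C)C)C(=O)OC)C[C@H]1CC=C(C)C | intermediate
39 | trimethylammonium iodide of Mannich base 38 | C=C1CC[C@@H]2C[C@H](C(=C)C)[C@@]2(C)CC[C@H](C(C[N+](C)(C)C)C(=O)OC)C[C@H]1CC=C(C)C.[I-] | intermediate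
40 | methyl 2-[(1R,5R,7S,10S,11R)-10-methyl-4-methylidene-5-(3-methylbut-2-en-1-yl)-11-(prop-1-en-2-yl)bicyclo[8.2.0]dodecan-7-yl]prop-2-enoate | C=C1CC[C@@H]2C[C@H](C(=C)C)[C@@]2(C)CC[C@H](C(=C)C(=O)OC)C[C@H]1CC=C(C)C | target

Total step count: 24. Longest linear sequence: 18 steps (steps 1–11, then 18–24); steps 12–17 prepare bromide 27 in parallel.

**Steps most likely to fail and their fallbacks**

Step 21 (key step). The bridged [3,3] transition state may not be reached before the lactone ketene acetal is lost by β-elimination to a ketene or by C-silylation, so that lactone is returned or degraded. The fallback keeps the 12 → 10 ring contraction but runs it through an ion pair with loss of CO2; it sets out from 16 and returns at 37. The dianion of 16 (LDA, 2.2 equiv, THF, −78 °C) is C-sulfonylated with PhSO2F to give the α-(phenylsulfonyl) ester F1. Oxidation and Wittig olefination as in step 11 give the enoate F2. Conjugate addition of 28 as in step 18, with one extra equivalent consumed by the acidic sulfonyl ester, gives the adduct F3. Deprotection as in step 19 gives the seco acid F4, which is kept cold, and Yamaguchi lactonisation gives the α-sulfonyl lactone F5. Pd(PPh3)4 (cat.) in dilute toluene at 60 °C ionises the allylic ester, the sulfonylacetate loses CO2 and the sulfone-stabilised carbanion closes onto either terminus of the symmetrical 2-substituted π-allyl unit (Tsuji–Saegusa decarboxylative allylation), giving the ring-contracted sulfone F6. Mg in MeOH removes the sulfone and delivers 37.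

Step 18. The β-branched Grignard reagent may add 1,2 or with low face selectivity, since the catalyst has to override two chiral partners. The fallback uses an auxiliary instead of a catalyst; it sets out from 17 and returns at 29. Horner–Wadsworth–Emmons reaction of 17 with 4-benzyl-3-[(diethoxyphosphoryl)acetyl]oxazolidin-2-one (enantiomer chosen for the C7 configuration of 29; LiCl, i-Pr2NEt, MeCN) gives the enoyl imide F7. The cuprate from 28 and CuBr·SMe2 (THF–Me2S, −78 → −20 °C) adds to the chelated imide anti to the benzyl group and gives the imide adduct F8. MeOMgBr in MeOH at 0 °C exchanges the auxiliary for the methyl ester and delivers 29.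

Step 5. The tetrahedral adduct may collapse at low temperature, so that ketone and aldehyde are exposed to MeLi and over-addition follows. The fallback avoids a carbon nucleophile; it sets out from 9 and returns at 10. Petasis methylenation of the lactone carbonyl (Cp2TiMe2, toluene, 70 °C) gives the cyclic enol ether F9. PPTS in wet acetone at 0 °C hydrolyses the enol ether faster than the ketal; the hemiketal opens, menthol is lost and 10 results.

Further compounds
F1 | step 21 | tert-butyl 2-[2-(3-hydroxypropyl)-2-methyl-3-(prop-1-en-2-yl)cyclobutyl]-2-(phenylsulfonyl)acetate (cyclobutane as in 16) | CC(C)(C)OC(=O)C(S(=O)(=O)c1ccccc1)[C@@H]2C[C@H](C(C)=C)[C@@]2(C)CCCO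
F2 | step 21 | methyl (2E)-5-{2-[2-tert-butoxy-2-oxo-1-(phenylsulfonyl)ethyl]-1-methyl-4-(prop-1-en-2-yl)cyclobutyl}pent-2-enoate | CC(C)(C)OC(=O)C(S(=O)(=O)c1ccccc1)[C@@H]2C[C@H](C(C)=C)[C@@]2(C)CC/C=C/C(=O)OC
F3 | step 21 | α-(phenylsulfonyl) analogue of diester 29 | CC(C)(C)OC(=O)C(S(=O)(=O)c1ccccc1)[C@@H]2C[C@H](C(C)=C)[C@@]2(C)CC[C@H](CC(=O)OC)C[C@H](C(=C)CO[Si](C)(C)C(C)(C)C)CC=C(C)C
F4 | step 21 | α-(phenylsulfonyl) analogue of seco acid 31 | OC(=O)C(S(=O)(=O)c1ccccc1)[C@@H]2C[C@H](C(C)=C)[C@@]2(C)CC[C@H](CC(=O)OC)C[C@H](C(=C)CO)CC=C(C)C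
F5 | step 21 | α-(phenylsulfonyl) analogue of lactone 33 | O=C1C(S(=O)(=O)c3ccccc3)[C@@H]2C[C@H](C(C)=C)[C@@]2(C)CC[C@H](CC(=O)OC)C[C@@H](CC=C(C)C)C(=C)CO1
F6 | step 21 | methyl 2-[10-methyl-4-methylidene-5-(3-methylbut-2-en-1-yl)-2-(phenylsulfonyl)-11-(prop-1-en-2-yl)bicyclo[8.2.0]dodecan-7-yl]acetate | C=C1CC(S(=O)(=O)c3ccccc3)[C@@H]2C[C@H](C(=C)C)[C@@]2(C)CC[C@H](CC(=O)OC)C[C@H]1CC=C(C)C
F7 | step 18 | tert-butyl 2-[(1S,2S,3R)-2-{(3E)-5-(4-benzyl-2-oxooxazolidin-3-yl)-5-oxopent-3-en-1-yl}-2-methyl-3-(prop-1-en-2-yl)cyclobutyl]acetate (hand of the auxiliary not drawn here or in F8) | CC(C)(C)OC(=O)C[C@@H]2C[C@H](C(C)=C)[C@@]2(C)CC/C=C/C(=O)N3C(=O)OCC3Cc4ccccc4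
F8 | step 18 | N-acyl oxazolidinone analogue of diester 29 (auxiliary in place of OMe) | CC(C)(C)OC(=O)C[C@@H]2C[C@H](C(C)=C)[C@@]2(C)CC[C@H](CC(=O)N3C(=O)OCC3Cc4ccccc4)C[C@H](C(=C)CO[Si](C)(C)C(C)(C)C)CC=C(C)C
F9 | step 5 | 5-[3-(tert-butyldimethylsilyloxy)propyl]-6,6-diethoxy-4-[(1R,2S,5R)-menthyloxy]-2-methylidene-3-oxabicyclo[3.2.0]heptane (stereocentres as in 9) | CCOC2(OCC)C[C@@H]3C(=C)O[C@@H](O[C@@H]4C[C@H](C)CC[C@H]4C(C)C)[C@]23CCCO[Si](C)(C)C(C)(C)C
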